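# Total synthesis of the target (haterumalide NA skeleton), from 2-deoxy-D-glucose

**Retrosynthesis**
1. The 14-membered lactone is closed last by an intramolecular Nozaki–Hiyama–Kishi (NHK) reaction. It joins a (Z)-vinyl iodide (C4) to the aldehyde of a C13 3-oxopropanoate ester (C3) and sets C3. Acetylation, PMB removal and methyl ester hydrolysis then finish the synthesis.
2. The (Z)-vinyl iodide comes from a C5 aldehyde by Stork–Zhao–Wittig olefination. The E-trisubstituted C16=C17 side chain comes from cross-metathesis of a C16 vinyl carbinol ether with methyl 3-methylbut-3-enoate.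
3. The (Z)-chloroalkene (C7=C8) comes from a B-alkyl Suzuki coupling of a 2-vinyl-THF-derived alkylborane with a 1,1-dichloroalkene.
4. The THF (C11–O–C14) forms first, by 5-exo selenoetherification of the Wittig alkene derived from 2-deoxy-D-glucose. The sugar supplies the C13/C14/C15 stereotriad, which matches the target (3R,4S,5R in the hexanal numbering).
5. Ring order: THF first (steps 3–4), then the macrolactone (ester in step 17, ring closure by C3–C4 bond formation in step 19).

**Assumptions**
- The target is haterumalide NA, with the 2,5-trans THF exactly as the SMILES encodes.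
- Unprotected 2-deoxy-D-glucose tolerates an excess of Wittig ylide.
- Minor diastereomers and acetal epimers are separable or converge.
- The macrocyclic NHK gives the 3R alcohol.

---

**Step 1**
Reactants: 1 (2-deoxy-D-glucose, (3R,4S,5R)-3,4,5,6-tetrahydroxyhexanal)
Product: 2 ((2R,3S,4R,6Z)-oct-6-ene-1,2,3,4-tetrol)
Conditions: Ph3P+Et Br–, KOtBu (≥5 equiv), THF, 0 °C → 65 °C
Reagents that add atoms: ethyltriphenylphosphonium bromide, CC[P+](c1ccccc1)(c1ccccc1)c1ccccc1.[Br-]
Why: Wittig olefination of the masked aldehyde with a non-stabilised ylide gives the Z-propenyl chain (C9–C10). The C13–C15 stereocentres are untouched.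

**Step 2**
Reactants: 2
Product: 3 (C15/C16 4-methoxybenzylidene acetal of 2)
Conditions: 4-MeOC6H4CH(OMe)2, CSA (cat.), DMF, 40 °C, reduced pressure
Reagents that add atoms: anisaldehyde dimethyl acetal, COC(OC)c1ccc(OC)cc1
Why: Acetal exchange selectively protects the terminal 1,2-diol as a five-membered acetal. C13-OH and C14-OH stay free, and the acetal carbon is a mixture of epimers that is destroyed in step 8.

**Step 3**
Reactants: 3
Product: 4 (2-(1-phenylselenoethyl)THF acetal; C10 epimeric mixture)
Conditions: PhSeCl, K2CO3, CH2Cl2, –78 °C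
Reagents that add atoms: benzeneselenenyl chloride, Cl[Se]c1ccccc1
Why: 5-exo-trig selenoetherification by anti addition. Only C14-OH can close a five-membered ring (C15 is blocked, and C13 would need a 4-exo closure). A chair-like transition state with C15 pseudo-equatorial places the C11 substituent trans to C14 and C13, which is the required (11R) configuration. C10 epimers are irrelevant.

**Step 4**
Reactants: 4
Product: 5 (2-vinyl THF, C13-OH free)
Conditions: 30% H2O2, pyridine, CH2Cl2, 0 → 23 °C
Reagents that add atoms: none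
Why: Selenoxide syn-elimination occurs away from the ring-oxygen-bearing C11, giving the terminal vinyl group (C9=C10). C11 is retained.

**Step 5**
Reactants: 5
Product: 6 (C13-OTBS ether of 5)
Conditions: TBSCl, imidazole, DMF, 23 °C
Reagents that add atoms: tert-butyldimethylsilyl chloride, CC(C)(C)[Si](C)(C)Cl
Why: Silylation masks the only free OH so that later oxidation and hydroboration are clean. No stereocentre is affected.

**Step 6**
Reactants: 7 (3-(tert-butyldimethylsilyloxy)propanal)
Product: 8 (1,1-dichloro-4-(TBSO)but-1-ene)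
Conditions: PPh3, CCl4, CH2Cl2, 0 → 23 °C
Reagents that add atoms: carbon tetrachloride, ClC(Cl)(Cl)Cl
Why: Ramirez dichloromethylenation converts the aldehyde to the 1,1-dichloroalkene (C8, C7, C6, C5 unit).

**Step 7**
Reactants: 6; 8
Product: 9 (THF with C10–C9–C8(Cl)=C7 chain, (Z)-chloroalkene)
Conditions: 9-BBN, THF, 23 °C; then 8, Pd(dppf)Cl2 (5 mol%), K3PO4 (aq), THF, 60 °C
Reagents that add atoms: none
Why: Anti-Markovnikov hydroboration of the vinyl group gives a primary B-alkyl-9-BBN, which undergoes Suzuki–Miyaura coupling at the less hindered C–Cl bond (trans to C6) with retention. The remaining cis Cl gives the Z-chloroalkene.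

**Step 8**
Reactants: 9
Product: 10 (C15-OPMB, C16-OH)
Conditions: DIBAL-H (3 equiv), CH2Cl2, –78 → 0 °C
Reagents that add atoms: none
Why: Reductive opening of the PMP acetal. Aluminium binds the less hindered primary oxygen and hydride goes to the acetal carbon, leaving the PMB ether on the secondary C15-O. No stereocentre changes.

**Step 9**
Reactants: 10
Product: 11 (C16 aldehyde)
Conditions: Dess–Martin periodinane, NaHCO3, CH2Cl2, 23 °C
Reagents that add atoms: none
Why: Mild oxidation of the primary alcohol. The α-alkoxy aldehyde is used crude to avoid epimerisation at C15.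

**Step 10**
Reactants: 11
Product: 12 (C15–CH=CH2, C16=C17)
Conditions: Ph3P+CH3 Br–, KOtBu, THF, –78 → 0 °C
Reagents that add atoms: methyltriphenylphosphonium bromide, C[P+](c1ccccc1)(c1ccccc1)c1ccccc1.[Br-]
Why: Wittig methylenation of the aldehyde with an unstabilised ylide at low temperature keeps C15 configurationally intact.

**Step 11**
Reactants: 12
Product: 13 (C5-OH)
Conditions: CSA (0.2 equiv), MeOH/CH2Cl2 (1:1), 0 °C
Reagents that add atoms: none
Why: Acid-catalysed methanolysis removes the unhindered primary TBS ether selectively. The ring secondary C13-OTBS and the PMB ether survive.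

**Step 12**
Reactants: 13
Product: 14 (C5 aldehyde, β,γ-unsaturated)
Conditions: Dess–Martin periodinane, NaHCO3, CH2Cl2, 0 °C
Reagents that add atoms: none
Why: Mild oxidation avoids conjugation of the β,γ-unsaturated aldehyde. It is used immediately.

**Step 13**
Reactants: 14
Product: 15 ((Z)-vinyl iodide, C4(I)(Me)=C5H)
Conditions: Ph3P+Et I–, NaHMDS, THF; then I2; then NaHMDS, HMPA, –78 °C; then 14
Reagents that add atoms: ethyltriphenylphosphonium iodide, CC[P+](c1ccccc1)(c1ccccc1)c1ccccc1.[I-]; iodine, II
Why: Stork–Zhao–Wittig olefination with the α-iodo ylide (Ph3P=C(I)CH3). It is Z-selective, with I cis to C6 on the new trisubstituted alkene, and that geometry is what the NHK later transfers to the C3 substituent.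

**Step 14**
Reactants: 15; 16 (methyl 3-methylbut-3-enoate)
Product: 17 (E-trisubstituted C16=C17 side chain, methyl ester)
Conditions: Hoveyda–Grubbs II (10 mol%), 16 (5 equiv), CH2Cl2, 40 °C
Reagents that add atoms: none
Why: Cross-metathesis of the terminal vinyl of the allylic PMB ether with the 1,1-disubstituted alkene gives the thermodynamically favoured E-trisubstituted alkene. The hindered trisubstituted vinyl iodide and chloroalkene are inert.

**Step 15**
Reactants: 17
Product: 18 (C13-OH)
Conditions: HF·pyridine, pyridine, THF, 0 → 23 °C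
Reagents that add atoms: none
Why: Fluoride removes the secondary TBS ether, freeing C13-O for lactone formation. PMB, vinyl iodide and methyl ester are stable.

**Step 16**
Reactants: 19 (ethyl 3,3-diethoxypropanoate)
Product: 20 (3,3-diethoxypropanoic acid)
Conditions: LiOH, THF/H2O, 0 → 23 °C; neutral work-up (pH ≈ 5)
Reagents that add atoms: lithium hydroxide, [Li+].[OH-]
Why: Saponification gives the acid, which carries the masked C3 aldehyde.

**Step 17**
Reactants: 18; 20
Product: 21 (C13 3,3-diethoxypropanoate ester)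
Conditions: EDC·HCl, DMAP, CH2Cl2, 0 → 23 °C
Reagents that add atoms: none
Why: Steglich esterification of the sole free alcohol forms the C1–O–C13 ester. C13 is not epimerisable.

**Step 18**
Reactants: 21
Product: 22 (C13 3-oxopropanoate ester, C3 aldehyde)
Conditions: TMSOTf, 2,6-lutidine, CH2Cl2, 0 °C; then H2O
Reagents that add atoms: water, O
Why: Non-Brønsted-acidic conversion of the diethyl acetal to the aldehyde, so the allylic PMB ether and vinyl iodide are not ionised.

**Step 19**
Reactants: 22
Product: 23 (14-membered macrolactone, C3-OH, PMB ether, methyl ester)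
Conditions: CrCl2 (10 equiv), NiCl2 (0.05 equiv), DMF, 0.002 M, 23 °C, syringe-pump addition over 8 h
Reagents that add atoms: none
Why: Intramolecular Nozaki–Hiyama–Kishi reaction. The Ni/Cr alkenyl species forms with retention of the Z geometry (C3 ends cis to C6) and adds to the aldehyde. C3 is set by macrocyclic conformational bias, assumed to give 3R.

**Step 20**
Reactants: 23
Product: 24 (C3-OAc)
Conditions: Ac2O, DMAP, pyridine, CH2Cl2, 0 → 23 °C
Reagents that add atoms: acetic anhydride, CC(=O)OC(C)=O
Why: Acylation of the allylic alcohol with retention at C3.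

**Step 21**
Reactants: 24
Product: 25 (haterumalide NA methyl ester, C15-OH)
Conditions: DDQ, CH2Cl2/pH 7 phosphate buffer (10:1), 0 °C, 30 min
Reagents that add atoms: none
Why: Oxidative PMB removal is fast at 0 °C. The buffer protects the acid-sensitive allylic systems and the bis-allylic C6H2.

**Step 22**
Reactants: 25
Product: 26 (target)
Conditions: Me3SnOH, 1,2-dichloroethane, 60 °C
Reagents that add atoms: trimethyltin hydroxide, C[Sn](C)(C)O
Why: Me3SnOH hydrolyses the unhindered methyl ester selectively and leaves the macrolactone and the C3 acetate intact. No stereocentre or alkene is affected, and the last product is the target.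

---

**Compound list**

| # | Name | SMILES | Role |
|---|---|---|---|
| 1 | 2-deoxy-D-glucose (aldehydo form) | O=CC[C@@H](O)[C@H](O)[C@H](O)CO | starting material |
| 2 | (2R,3S,4R,6Z)-oct-6-ene-1,2,3,4-tetrol | C/C=C\C[C@@H](O)[C@H](O)[C@H](O)CO | intermediate |
| 3 | C15/C16 PMP acetal of 2 | C/C=C\C[C@@H](O)[C@H](O)[C@H]1COC(c2ccc(OC)cc2)O1 | intermediate |
| 4 | 2-(1-phenylselenoethyl)THF acetal | CC([Se]c1ccccc1)[C@@H]2C[C@@H](O)[C@H](O2)[C@H]3COC(c4ccc(OC)cc4)O3 | intermediate |
| 5 | 2-vinyl THF acetal, C13-OH | C=C[C@@H]1C[C@@H](O)[C@H](O1)[C@H]2COC(c3ccc(OC)cc3)O2 | intermediate |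
| 6 | C13-OTBS ether | C=C[C@@H]1C[C@@H](O[Si](C)(C)C(C)(C)C)[C@H](O1)[C@H]2COC(c3ccc(OC)cc3)O2 | intermediate |
| 7 | 3-(TBSO)propanal | O=CCCO[Si](C)(C)C(C)(C)C | starting material |
| 8 | 1,1-dichloro-4-(TBSO)but-1-ene | ClC(Cl)=CCCO[Si](C)(C)C(C)(C)C | intermediate |
| 9 | Suzuki product (Z-chloroalkene, PMP acetal) | CC(C)(C)[Si](C)(C)OCC/C=C(\Cl)CC[C@@H]1C[C@@H](O[Si](C)(C)C(C)(C)C)[C@H](O1)[C@H]2COC(c3ccc(OC)cc3)O2 | intermediate |
| 10 | C15-OPMB, C16-OH | CC(C)(C)[Si](C)(C)OCC/C=C(\Cl)CC[C@@H]1C[C@@H](O[Si](C)(C)C(C)(C)C)[C@H](O1)[C@H](OCc2ccc(OC)cc2)CO | intermediate |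
| 11 | C16 aldehyde | CC(C)(C)[Si](C)(C)OCC/C=C(\Cl)CC[C@@H]1C[C@@H](O[Si](C)(C)C(C)(C)C)[C@H](O1)[C@H](OCc2ccc(OC)cc2)C=O | intermediate |
| 12 | C16 vinyl | CC(C)(C)[Si](C)(C)OCC/C=C(\Cl)CC[C@@H]1C[C@@H](O[Si](C)(C)C(C)(C)C)[C@H](O1)[C@H](OCc2ccc(OC)cc2)C=C | intermediate |
| 13 | C5-OH | OCC/C=C(\Cl)CC[C@@H]1C[C@@H](O[Si](C)(C)C(C)(C)C)[C@H](O1)[C@H](OCc2ccc(OC)cc2)C=C | intermediate |
| 14 | C5 aldehyde | O=CC/C=C(\Cl)CC[C@@H]1C[C@@H](O[Si](C)(C)C(C)(C)C)[C@H](O1)[C@H](OCc2ccc(OC)cc2)C=C | intermediate |
| 15 | (Z)-vinyl iodide | I/C(C)=C\C/C=C(\Cl)CC[C@@H]1C[C@@H](O[Si](C)(C)C(C)(C)C)[C@H](O1)[C@H](OCc2ccc(OC)cc2)C=C | intermediate |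
| 16 | methyl 3-methylbut-3-enoate | C=C(C)CC(=O)OC | starting material |
| 17 | cross-metathesis product | I/C(C)=C\C/C=C(\Cl)CC[C@@H]1C[C@@H](O[Si](C)(C)C(C)(C)C)[C@H](O1)[C@H](OCc2ccc(OC)cc2)/C=C(\C)CC(=O)OC | intermediate |
| 18 | C13-OH | I/C(C)=C\C/C=C(\Cl)CC[C@@H]1C[C@@H](O)[C@H](O1)[C@H](OCc2ccc(OC)cc2)/C=C(\C)CC(=O)OC | intermediate |
| 19 | ethyl 3,3-diethoxypropanoate | CCOC(=O)CC(OCC)OCC | starting material |
| 20 | 3,3-diethoxypropanoic acid | CCOC(CC(=O)O)OCC | intermediate |
| 21 | C13 diethoxypropanoate ester | I/C(C)=C\C/C=C(\Cl)CC[C@@H]1C[C@@H](OC(=O)CC(OCC)OCC)[C@H](O1)[C@H](OCc2ccc(OC)cc2)/C=C(\C)CC(=O)OC | intermediate |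
| 22 | C13 3-oxopropanoate ester | I/C(C)=C\C/C=C(\Cl)CC[C@@H]1C[C@@H](OC(=O)CC=O)[C@H](O1)[C@H](OCc2ccc(OC)cc2)/C=C(\C)CC(=O)OC | intermediate |
| 23 | macrolactone, C3-OH, PMB, methyl ester | O[C@@H]1CC(=O)O[C@@H]2C[C@@H](CC/C(Cl)=C/C/C=C\1C)O[C@@H]2[C@H](OCc3ccc(OC)cc3)/C=C(\C)CC(=O)OC | intermediate |
| 24 | C3-acetate of 23 | CC(=O)O[C@@H]1CC(=O)O[C@@H]2C[C@@H](CC/C(Cl)=C/C/C=C\1C)O[C@@H]2[C@H](OCc3ccc(OC)cc3)/C=C(\C)CC(=O)OC | intermediate |
| 25 | haterumalide NA methyl ester | CC(=O)O[C@@H]1CC(=O)O[C@@H]2C[C@@H](CC/C(Cl)=C/C/C=C\1C)O[C@@H]2[C@H](O)/C=C(\C)CC(=O)OC | intermediate |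
| 26 | haterumalide NA (target) | CC(=O)O[C@@H]1CC(=O)O[C@@H]2C[C@@H](CC/C(Cl)=C/C/C=C\1C)O[C@@H]2[C@H](O)/C=C(\C)CC(=O)O | target |

---

**Totals**
- Total steps: 22.
- Longest linear sequence: 20 steps, from 1 to 26 (steps 1–5, 7–15, 17–22).

**Three steps most likely to fail**
1. **Step 3 (C11 diastereoselectivity of the selenoetherification).** The 2,5-trans selectivity is assumed from a chair-like transition state.
   - Fallback: start from 2-deoxy-D-galactose (C14 epimer) and add vinylMgBr to the C11 aldehyde. Separate the carbinol epimers, then close the THF by SN2 of the C11 oxygen on a C14 mesylate with inversion. This gives the vinyl THF directly and fixes C11 by separation rather than by transition-state control.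
2. **Step 7 (chemo- and stereoselective Suzuki coupling at the unactivated dichloroalkene C–Cl bond).** The coupling may be sluggish or give the wrong chloride.
   - Fallback: build C7=C8 by chloro-Wittig olefination instead. Use the C7 aldehyde and the ylide of a (1-chloroalkyl)phosphonium salt derived from a THF–CH2CH2–CHO fragment, then separate the Z isomer. This replaces the cross-coupling disconnection with an olefination.
3. **Step 19 (NHK macrocyclisation, yield and C3 diastereoselectivity).** The β-acyloxy aldehyde is enolisable and the 14-membered ring closure is unproven on this substrate.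
   - Fallback: use an open-chain route. Perform an intermolecular NHK with an enantioenriched chromium catalyst, or oxidise epimeric C3 alcohols and reduce with CBS, to set C3 by reagent control. Then close the ring by Yamaguchi macrolactonisation of the seco-acid instead of by C–C bond formation.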